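## Retrosynthetic overview

- The target is the (3S)-isoflavan. Ring A and ring B are the same arene, a 2-prenylresorcinol substituted at its C4: C1' in ring B, C4a in ring A (whose ortho oxygen is O1). One bromide (5) therefore serves as nucleophile and, after a protecting-group exchange (6), as electrophile.
- Key disconnection: C3–C1' and C4–C4a are made together in a three-component enantioselective conjunctive cross-coupling of the ring B aryllithium, vinylboronic acid pinacol ester (C3 and C4) and the ring A aryl bromide. This step sets C3.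
- The boron left on C3 is then used to bring in C2 (Matteson homologation, stereoretentive) and O (oxidation).
- Both benzene rings are bought (4-bromoresorcinol). The pyran ring is the only ring formed, by O1–C2 Mitsunobu closure. Ring A carries triethylsilyl ethers and ring B carries MOM ethers, so only the ring A oxygen can close.
- The last step removes the two MOM groups under non-acidic conditions that spare the two prenyl groups.

Key step: step 4

Assumption: which antipode of the Mandyphos ligand gives (S)-10 is taken by analogy with aryl-migrating conjunctive couplings and would be checked on the first run by oxidising a sample of 10 to the carbinol; both antipodes are available, so the route does not depend on it.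

## Route

Step 1
Reactants: 1 4-bromobenzene-1,3-diol (4-bromoresorcinol)
Product: 2 1-bromo-2,4-bis(methoxymethoxy)benzene
Conditions: NaH, MOMCl, DMF, 0 °C → rt
Reagents that add atoms: chloromethyl methyl ether (MOMCl), COCCl
Why: Williamson O-alkylation of both phenoxides should give the bis-MOM ether, which is stable to the organolithium steps and directs the metalation of step 2.

Step 2
Reactants: 2 1-bromo-2,4-bis(methoxymethoxy)benzene; 3 1-bromo-3-methylbut-2-ene (prenyl bromide)
Product: 5 1-bromo-2,4-bis(methoxymethoxy)-3-(3-methylbut-2-en-1-yl)benzene, via [3-bromo-2,6-bis(methoxymethoxy)phenyl]lithium 4 (not isolated)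
Conditions: lithium 2,2,6,6-tetramethylpiperidide, THF, −78 °C; then CuBr·SMe2 (10 mol%), 3, −78 → 0 °C
Reagents that add atoms: none
Why: Directed ortho-metalation should take the hydrogen between the two MOM-oxy groups (the most acidic site; the hindered amide base does not exchange the bromine), and copper-catalysed SN2 allylation of the aryllithium with prenyl bromide then places the prenyl group between the two oxygens.

Step 3
Reactants: 5 1-bromo-2,4-bis(methoxymethoxy)-3-(3-methylbut-2-en-1-yl)benzene (the portion destined for ring A)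
Product: 6 1-bromo-3-(3-methylbut-2-en-1-yl)-2,4-bis(triethylsilyloxy)benzene
Conditions: TESOTf, 2,2'-bipyridyl, CH2Cl2, 0 °C → rt
Reagents that add atoms: triethylsilyl trifluoromethanesulfonate (TESOTf), CC[Si](CC)(CC)OS(=O)(=O)C(F)(F)F
Why: The silyl triflate–bipyridyl exchange of aromatic MOM ethers into aryl triethylsilyl ethers should give ring A a base-labile protection orthogonal to the MOM ethers of ring B, under buffered conditions that leave the prenyl alkene alone.

Step 4
Reactants: 5 1-bromo-2,4-bis(methoxymethoxy)-3-(3-methylbut-2-en-1-yl)benzene; 7 4,4,5,5-tetramethyl-2-vinyl-1,3,2-dioxaborolane (vinylboronic acid pinacol ester); 6 1-bromo-3-(3-methylbut-2-en-1-yl)-2,4-bis(triethylsilyloxy)benzene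
Product: 10 2-[(1S)-1-[2,4-bis(methoxymethoxy)-3-(3-methylbut-2-en-1-yl)phenyl]-2-[3-(3-methylbut-2-en-1-yl)-2,4-bis(triethylsilyloxy)phenyl]ethyl]-4,4,5,5-tetramethyl-1,3,2-dioxaborolane, via [2,4-bis(methoxymethoxy)-3-(3-methylbut-2-en-1-yl)phenyl]lithium 8 (not isolated), via lithium aryl(vinyl)pinacolatoborate 9 (not isolated)
Conditions: 5, t-BuLi (2 equiv), Et2O, −78 °C; then 7, −78 °C → rt; solvent exchanged for THF; then 6, Pd(OAc)2 (2 mol%), Mandyphos ligand (2.4 mol%; (Rp,Rp)-1,1'-bis[bis(4-methoxy-3,5-dimethylphenyl)phosphino]-2,2'-bis[(S)-(dimethylamino)(phenyl)methyl]ferrocene or its mirror image, chosen to give S), NaOTf, 60 °C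
Reagents that add atoms: none
Why: Bromine–lithium exchange on 5 gives aryllithium 8, which adds to boron of 7 to give ate complex 9; zerovalent palladium carrying the Mandyphos ligand inserts into the C–Br bond of 6, the aryl–palladium species (bromide removed by NaOTf) binds the vinyl group of 9 and triggers a 1,2-metalate shift in which the ring B aryl moves from boron to the boron-bearing carbon anti to palladium (bond C3–C1'), and reductive elimination then forms C4–C4a. The closest known reaction is the Pd/Mandyphos-catalysed enantioselective conjunctive cross-coupling of vinylboron ate complexes with aryl triflates or halides, in which aryl groups are established migrating groups and sodium triflate scavenges halide. No ring is closed in this step. The new stereocentre C3 is set by the chiral ferrocenyl bisphosphine, which selects the face of the vinyl group that binds palladium during the stereospecific anti shift (catalyst control, S with the chosen ligand antipode). The step needs the metalate shift to outrun direct Suzuki-type transfer of aryl or vinyl from boron and β-hydride elimination: the electron-rich migrating aryl, the wide-bite-angle ligand and halide scavenging favour the shift, and the trisubstituted prenyl alkenes do not compete with the boron-activated vinyl group for palladium.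

Step 5
Reactants: 10 the (1S)-benzylic pinacol boronate
Product: 11 2-[(2S)-2-[2,4-bis(methoxymethoxy)-3-(3-methylbut-2-en-1-yl)phenyl]-3-[3-(3-methylbut-2-en-1-yl)-2,4-bis(triethylsilyloxy)phenyl]propyl]-4,4,5,5-tetramethyl-1,3,2-dioxaborolane
Conditions: ICH2Cl, n-BuLi, THF, −78 °C → rt
Reagents that add atoms: chloroiodomethane, ClCI
Why: Matteson homologation: chloromethyllithium formed in the flask adds to boron and the secondary benzylic carbon C3 migrates to CH2 with loss of chloride and retention at C3, which installs C2; the boronate is isolated so that no alkyl iodide is present when the phenols are freed in step 6.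

Step 6
Reactants: 11 the (2S)-homologated pinacol boronate
Product: 13 4-[(2S)-2-[2,4-bis(methoxymethoxy)-3-(3-methylbut-2-en-1-yl)phenyl]-3-hydroxypropyl]-2-(3-methylbut-2-en-1-yl)benzene-1,3-diol, via (2S)-bis(triethylsilyl) propanol 12 (not isolated)
Conditions: H2O2 (30%), 2 M NaOH, THF, 0 °C → rt, stirred on until both silyl ethers are cleaved
Reagents that add atoms: hydrogen peroxide, OO
Why: Alkaline peroxide oxidation of the primary C–B bond should give the C2 alcohol, and the same aqueous hydroxide should hydrolyse the two aryl triethylsilyl ethers of ring A, while the MOM acetals of ring B, the prenyl alkenes and C3 are not touched.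

Step 7
Reactants: 13 the (2S)-triol
Product: 14 (3S)-3-[2,4-bis(methoxymethoxy)-3-(3-methylbut-2-en-1-yl)phenyl]-8-(3-methylbut-2-en-1-yl)-3,4-dihydro-2H-chromen-7-ol
Conditions: PPh3, DIAD, THF (dilute), 0 °C → rt
Reagents that add atoms: none
Why: Intramolecular Mitsunobu etherification should close the pyran ring by 6-exo-tet attack of the ring A phenol ortho to the side chain (O1) on the activated primary C2; the para hydroxyl cannot reach, the ring B oxygens are masked, and C3 takes no part.

Step 8
Reactants: 14 the (3S)-bis-MOM isoflavan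
Product: 15 (3S)-3-[2,4-dihydroxy-3-(3-methylbut-2-en-1-yl)phenyl]-8-(3-methylbut-2-en-1-yl)-3,4-dihydro-2H-chromen-7-ol (CNP0310990.1)
Conditions: TMSOTf, 2,2'-bipyridyl, CH2Cl2, 0 °C → rt; then H2O
Reagents that add atoms: none
Why: The silyl triflate–bipyridyl cleavage of aromatic MOM ethers passes through aryl trimethylsilyl ethers that hydrolyse on adding water, and because the medium stays buffered by bipyridyl the ortho-prenylphenols should not cyclise to dimethylchromans as they do under protic acid.

## Compound list

1 | 4-bromobenzene-1,3-diol (4-bromoresorcinol) | Oc1ccc(Br)c(O)c1 | starting material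
2 | 1-bromo-2,4-bis(methoxymethoxy)benzene | COCOc1ccc(Br)c(OCOC)c1 | intermediate
3 | 1-bromo-3-methylbut-2-ene (prenyl bromide) | CC(C)=CCBr | starting material
4 | [3-bromo-2,6-bis(methoxymethoxy)phenyl]lithium | COCOc1ccc(Br)c(OCOC)c1[Li] | intermediate
5 | 1-bromo-2,4-bis(methoxymethoxy)-3-(3-methylbut-2-en-1-yl)benzene | CC(C)=CCc1c(OCOC)ccc(Br)c1OCOC | intermediate
6 | 1-bromo-3-(3-methylbut-2-en-1-yl)-2,4-bis(triethylsilyloxy)benzene | CC(C)=CCc1c(O[Si](CC)(CC)CC)ccc(Br)c1O[Si](CC)(CC)CC | intermediate
7 | 4,4,5,5-tetramethyl-2-vinyl-1,3,2-dioxaborolane | C=CB1OC(C)(C)C(C)(C)O1 | starting material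
8 | [2,4-bis(methoxymethoxy)-3-(3-methylbut-2-en-1-yl)phenyl]lithium | CC(C)=CCc1c(OCOC)ccc([Li])c1OCOC | intermediate
9 | lithium [2,4-bis(methoxymethoxy)-3-(3-methylbut-2-en-1-yl)phenyl](vinyl)(pinacolato)borate | [Li+].C=C[B-]1(OC(C)(C)C(C)(C)O1)c1ccc(OCOC)c(CC=C(C)C)c1OCOC | intermediate
10 | 2-[(1S)-1-[2,4-bis(methoxymethoxy)-3-(3-methylbut-2-en-1-yl)phenyl]-2-[3-(3-methylbut-2-en-1-yl)-2,4-bis(triethylsilyloxy)phenyl]ethyl]-4,4,5,5-tetramethyl-1,3,2-dioxaborolane | CC(C)=CCc1c(OCOC)ccc([C@H](Cc2ccc(O[Si](CC)(CC)CC)c(CC=C(C)C)c2O[Si](CC)(CC)CC)B2OC(C)(C)C(C)(C)O2)c1OCOC | intermediate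
11 | 2-[(2S)-2-[2,4-bis(methoxymethoxy)-3-(3-methylbut-2-en-1-yl)phenyl]-3-[3-(3-methylbut-2-en-1-yl)-2,4-bis(triethylsilyloxy)phenyl]propyl]-4,4,5,5-tetramethyl-1,3,2-dioxaborolane | CC(C)=CCc1c(OCOC)ccc([C@H](Cc2ccc(O[Si](CC)(CC)CC)c(CC=C(C)C)c2O[Si](CC)(CC)CC)CB2OC(C)(C)C(C)(C)O2)c1OCOC | intermediate
12 | (2S)-2-[2,4-bis(methoxymethoxy)-3-(3-methylbut-2-en-1-yl)phenyl]-3-[3-(3-methylbut-2-en-1-yl)-2,4-bis(triethylsilyloxy)phenyl]propan-1-ol | CC(C)=CCc1c(OCOC)ccc([C@H](Cc2ccc(O[Si](CC)(CC)CC)c(CC=C(C)C)c2O[Si](CC)(CC)CC)CO)c1OCOC | intermediate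
13 | 4-[(2S)-2-[2,4-bis(methoxymethoxy)-3-(3-methylbut-2-en-1-yl)phenyl]-3-hydroxypropyl]-2-(3-methylbut-2-en-1-yl)benzene-1,3-diol | CC(C)=CCc1c(OCOC)ccc([C@H](Cc2ccc(O)c(CC=C(C)C)c2O)CO)c1OCOC | intermediate
14 | (3S)-3-[2,4-bis(methoxymethoxy)-3-(3-methylbut-2-en-1-yl)phenyl]-8-(3-methylbut-2-en-1-yl)-3,4-dihydro-2H-chromen-7-ol | CC(C)=CCc1c(OCOC)ccc([C@H]2COc3c(ccc(O)c3CC=C(C)C)C2)c1OCOC | intermediate
15 | (3S)-3-[2,4-dihydroxy-3-(3-methylbut-2-en-1-yl)phenyl]-8-(3-methylbut-2-en-1-yl)-3,4-dihydro-2H-chromen-7-ol | CC(C)=CCc1c(O)ccc([C@H]2COc3c(ccc(O)c3CC=C(C)C)C2)c1O | target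

## Step count and risks

Total step count: 8. Longest linear sequence: 8 steps (1 → 2 → 5 → 6 → 10 → 11 → 13 → 14 → 15); compound 5 is used twice, once directly and once as 6.

Steps most likely to fail:

1. Step 4 (key step). Direct transfer of the aryl or vinyl group from boron to the hindered, electron-rich aryl–palladium species (Suzuki-type coupling), slow oxidative addition into the ortho-silyloxy bromide, or eroded facial selectivity caused by the ortho substituents on both partners may lower yield or enantiopurity. Fallback (two-component lithiation–borylation, the same aryl 1,2-shift from boron to C3 but with the stereocentre set by a stoichiometric chiral diamine): the route sets out from 5 through its aryllithium 8 and comes back at 10. Aryllithium 8 would be opened onto ethylene oxide (BF3·OEt2, −78 °C) to give 2-[2,4-bis(methoxymethoxy)-3-(3-methylbut-2-en-1-yl)phenyl]ethan-1-ol F1. N,N-Diisopropylcarbamoyl chloride and Et3N would convert it into the N,N-diisopropylcarbamate F2, and TESOTf/2,2'-bipyridyl would exchange its MOM groups to give the bis(triethylsilyl) carbamate F3. Separately, 8 and 2-isopropoxy-4,4,5,5-tetramethyl-1,3,2-dioxaborolane would give the ring B aryl pinacol boronate F4. Deprotonation of F3 with s-BuLi/(+)-sparteine (Et2O, −78 °C; removal of the pro-R hydrogen by the usual rule) should give the configurationally stable (R)-α-lithio carbamate F5. This would be borylated with retention by F4 to the boronate complex F6, whose aryl group migrates with inversion and loss of the carbamate (MgBr2·OEt2, warming) to give 10.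

2. Step 3. The acetal-to-silyl exchange may stall at the oxygen flanked by bromine and prenyl, leaving mixed acetal/silyl ethers. Fallback (deprotection and separate silylation instead of one-flask exchange): the route sets out from 5 and comes back at 6. TMSOTf/2,2'-bipyridyl followed by water would free 4-bromo-2-(3-methylbut-2-en-1-yl)benzene-1,3-diol F7, and TESCl with imidazole in DMF would then silylate both phenols to give 6.

3. Step 2. Metalation next to a bromoarene may be incomplete or accompanied by bromine migration between aryllithiums, and the allylation may partly go SN2' to the reverse-prenyl isomer. Fallback (prenylation before bromination, so that no aryllithium ever carries bromine): the route sets out from 3 and comes back at 5. 1,3-Bis(methoxymethoxy)benzene F8 would be lithiated between its two oxygens (n-BuLi, THF, 0 °C) to [2,6-bis(methoxymethoxy)phenyl]lithium F9. Alkylation with 3 (CuBr·SMe2 cat.) would give 1,3-bis(methoxymethoxy)-2-(3-methylbut-2-en-1-yl)benzene F10. Electrophilic bromination with NBS in MeCN at low temperature should go at the only activated ring position, para to one oxygen and ortho to the other, to give 5.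

Further compounds

F1 | step 4 | 2-[2,4-bis(methoxymethoxy)-3-(3-methylbut-2-en-1-yl)phenyl]ethan-1-ol | CC(C)=CCc1c(OCOC)ccc(CCO)c1OCOC
F2 | step 4 | 2-[2,4-bis(methoxymethoxy)-3-(3-methylbut-2-en-1-yl)phenyl]ethyl N,N-diisopropylcarbamate | CC(C)=CCc1c(OCOC)ccc(CCOC(=O)N(C(C)C)C(C)C)c1OCOC
F3 | step 4 | 2-[3-(3-methylbut-2-en-1-yl)-2,4-bis(triethylsilyloxy)phenyl]ethyl N,N-diisopropylcarbamate | CC(C)=CCc1c(O[Si](CC)(CC)CC)ccc(CCOC(=O)N(C(C)C)C(C)C)c1O[Si](CC)(CC)CC
F4 | step 4 | 2-[2,4-bis(methoxymethoxy)-3-(3-methylbut-2-en-1-yl)phenyl]-4,4,5,5-tetramethyl-1,3,2-dioxaborolane | CC(C)=CCc1c(OCOC)ccc(B2OC(C)(C)C(C)(C)O2)c1OCOC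
F5 | step 4 | (1R)-1-lithio-2-[3-(3-methylbut-2-en-1-yl)-2,4-bis(triethylsilyloxy)phenyl]ethyl N,N-diisopropylcarbamate | CC(C)=CCc1c(O[Si](CC)(CC)CC)ccc(C[C@@H]([Li])OC(=O)N(C(C)C)C(C)C)c1O[Si](CC)(CC)CC
F6 | step 4 | lithium boronate complex of F5 and F4 (boron in place of lithium, retention) | [Li+].CC(C)=CCc1c(O[Si](CC)(CC)CC)ccc(C[C@@H]([B-]2(OC(C)(C)C(C)(C)O2)c2ccc(OCOC)c(CC=C(C)C)c2OCOC)OC(=O)N(C(C)C)C(C)C)c1O[Si](CC)(CC)CC
F7 | step 3 | 4-bromo-2-(3-methylbut-2-en-1-yl)benzene-1,3-diol | CC(C)=CCc1c(O)ccc(Br)c1O
F8 | step 2 | 1,3-bis(methoxymethoxy)benzene | COCOc1cccc(OCOC)c1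
F9 | step 2 | [2,6-bis(methoxymethoxy)phenyl]lithium | [Li]c1c(OCOC)cccc1OCOC
F10 | step 2 | 1,3-bis(methoxymethoxy)-2-(3-methylbut-2-en-1-yl)benzene | CC(C)=CCc1c(OCOC)cccc1OCOC
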